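Its constants are those of an exercise; the rest is arithmetic.

A closed flask cannot start below its own charge, so before the next run I had to choose whether the substrate went into the flask or through the tank.

- north-west: substrate 1.5 M; a single well-mixed tank run continuously and read at steady state, 4.0 h in it on average
- south-east: substrate 1.5 M; time 4.0 h; a closed flask charged with all of it at once and left for 4.0 h

    substrate + by-product → side product (k1 = 0.0013 M⁻¹ min⁻¹)
    2 substrate → homo dimer (k2 = 0.20 M⁻¹ min⁻¹)
    substrate ⇌ target + by-product (K3 = 3.1 M, k3 = 0.028 min⁻¹)

- the set-up with the highest amount of target at the outlet or at the end, in percent of the substrate put in ("none" if the first two lie within 2 percentage points) (north-west / south-east / none)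
- amount of target at the outlet or at the end, in percent of the substrate put in, north-west
- amount of target at the outlet or at the end, in percent of the substrate put in, south-east

- in percentages every species weighs as the substrate in it: one homo dimer counts as two
- for a step with 2 of a species take k times the square, and two of it per event
- the stated concentrations are those of everything mixed, before any reaction; amounts are the same in each set-up
- run time (south-east): 4.0 h

The choice hung on one quantity, which I called the split: substrate going to homo dimer per substrate going forward to target at a given moment, or twice the dimerisation constant times [substrate] over the forward constant of the reversible step, a selectivity factor that falls as [substrate] falls. At the charge it was 21.4.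

I set aside the side product and the way back. The forward half-life of substrate, the way back not counted, was 24.8 min, and 4.0 h is 9.68 of these, so in my reckoning I let [substrate] in the flask fall to zero. Its split then runs down from the charge to zero, and averaging the target's share over that descent gives:

south-east: ln(1 + 21.4) / 21.4 = 14.5%

The tank holds one [substrate], which the balance over its mean holding time gives:

north-west: 1.5 M = 7.72 [substrate] + 96.0 M⁻¹ [substrate] squared, so [substrate] = 0.0911 M

At that level the split gives the tank 40.8%.

The tank promised more target than the flask, so I chose the tank, although my figures still lacked the way back.

The forecast also chose north-west, with 25.4% (23.5% to 27%) for the tank and 12.9% (11.5% to 14.5%) for the flask, on the ground that “the well-mixed tank holds substrate low from the start”. My tank figure stood higher than its range.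

The simulation gave north-west, with 25.4% in the tank and 12.8% in the flask.

The tank held [substrate] at 0.102 M, a split of 1.46. With the conversion to homo dimer struck out, the tank gave 64.9% and the flask 70.9%, so that conversion is what put the tank ahead. Striking out instead the backward run from target + by-product to substrate lifted the tank to 40.5%, so that backward run accounts for a part of the tank's shortfall. The same flask charged at 0.90 M has a split of 12.9, which gave me 20.4%, and its simulation read 18.5%.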